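## Retrosynthetic overview

1. Dehydroglyasperin C ⇐ its 7,4'-bis-silyl ether, unmasked with buffered fluoride (no acid, so the 2'-hydroxy-isoflav-3-ene cannot close to a pterocarpan).
2. Bis-silyl isoflav-3-ene ⇐ ring A salicylaldehyde + ring B 3-methylene-benzofuran-2(3H)-one (released from an ammonium salt), joined in one flask by oxa-Michael addition, aldol closure, acyl transfer and loss of CO2. C2 is the Mannich CH2, C3 the lactone α-carbon, C4 the aldehyde carbon; the lactone C=O leaves as CO2 and the lactone ring oxygen becomes the free 2'-OH.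
3. Ring order: rings A and B are bought as arenes. In the key operation ring C closes first (spiro aldol), then a four-membered β-lactone ring forms across C3–C4 and is expelled as CO2, leaving the C3=C4 bond.
4. Ring A aldehyde ⇐ 2,4,6-trihydroxybenzaldehyde: bis-MOM protection, O-tert-prenylation/Claisen (prenyl placed beside the future OMe), O-methylation, MOM removal, para-silylation.
5. Ring B salt ⇐ 6-hydroxybenzofuran-2(3H)-one: silylation, then Mannich reaction and quaternisation.

Assumption: the target has no stereocentre and no stereogenic double bond, so it is made as the single achiral compound drawn and no enantioselective step is needed.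

## Route

Step 1
Reactants: 1 2,4,6-trihydroxybenzaldehyde
Product: 2 2-hydroxy-4,6-bis(methoxymethoxy)benzaldehyde
Conditions: MOMCl (2.2 equiv), iPr2NEt (2.5 equiv), CH2Cl2, 0 °C to rt
Reagents that add atoms: chloromethyl methyl ether, COCCl
Why: The para OH and one ortho OH are etherified (Williamson-type acetal ether formation) while the last ortho OH stays free because it is locked in the hydrogen bond to the formyl oxygen.

Step 2
Reactants: 2 2-hydroxy-4,6-bis(methoxymethoxy)benzaldehyde
Product: 4 2-hydroxy-4,6-bis(methoxymethoxy)-3-(3-methylbut-2-en-1-yl)benzaldehyde, via tert-prenyl aryl ether 3 (not isolated)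
Conditions: tert-butyl (2-methylbut-3-en-2-yl) carbonate (1.5 equiv), Pd(PPh3)4 (3 mol%), THF, 0 °C to rt; SiO2 plug; PhMe, 110 °C
Reagents that add atoms: tert-butyl (2-methylbut-3-en-2-yl) carbonate, C=CC(C)(C)OC(=O)OC(C)(C)C
Why: Zerovalent palladium ionises the tertiary carbonate and the acidic chelated phenol captures the 1,1-dimethyl-π-allyl complex at its more substituted end (Tsuji–Trost O-allylation); after the catalyst is removed, the 1,1-dimethylallyl ether undergoes an aromatic Claisen [3,3] shift into C3, the only free ortho position, which gives the linear prenyl group (no stereocentre).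

Step 3
Reactants: 4 2-hydroxy-4,6-bis(methoxymethoxy)-3-(3-methylbut-2-en-1-yl)benzaldehyde
Product: 5 2-methoxy-4,6-bis(methoxymethoxy)-3-(3-methylbut-2-en-1-yl)benzaldehyde
Conditions: MeI (3 equiv), K2CO3 (2 equiv), DMF, rt to 40 °C
Reagents that add atoms: iodomethane, CI
Why: Williamson O-methylation of the one free (chelated) phenol fixes the future 5-OMe next to the prenyl group; MOM ethers, aldehyde and olefin are inert to K2CO3/MeI.

Step 4
Reactants: 5 2-methoxy-4,6-bis(methoxymethoxy)-3-(3-methylbut-2-en-1-yl)benzaldehyde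
Product: 6 4,6-dihydroxy-2-methoxy-3-(3-methylbut-2-en-1-yl)benzaldehyde
Conditions: 3 M HCl, MeOH, 40 °C, 2 h
Reagents that add atoms: none
Why: Acid-catalysed acetal exchange with methanol removes both MOM groups under conditions mild enough that the prenyl olefin does not cyclise onto the neighbouring phenol (acetal cleavage).

Step 5
Reactants: 6 4,6-dihydroxy-2-methoxy-3-(3-methylbut-2-en-1-yl)benzaldehyde
Product: 7 6-hydroxy-2-methoxy-3-(3-methylbut-2-en-1-yl)-4-[(triisopropylsilyl)oxy]benzaldehyde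
Conditions: iPr3SiCl (1.1 equiv), imidazole (2.2 equiv), DMF, 0 °C to rt
Reagents that add atoms: chlorotriisopropylsilane, CC(C)[Si](Cl)(C(C)C)C(C)C
Why: Silyl ether formation is para-selective because the para OH is the more acidic and free one, while the ortho OH is hydrogen-bonded to the aldehyde; masking the para oxygen as a neutral donor keeps the aldehyde electrophilic for step 8.

Step 6
Reactants: 8 6-hydroxybenzofuran-2(3H)-one
Product: 9 6-[(triisopropylsilyl)oxy]benzofuran-2(3H)-one
Conditions: iPr3SiCl (1.1 equiv), imidazole (2.0 equiv), CH2Cl2, 0 °C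
Reagents that add atoms: chlorotriisopropylsilane, CC(C)[Si](Cl)(C(C)C)C(C)C
Why: Chemoselective O-silylation of the phenol (silyl ether formation); imidazole does not deprotonate the lactone, and base-mediated O-alkylation is avoided because the lactone C–H is more acidic than the phenol.

Step 7
Reactants: 9 6-[(triisopropylsilyl)oxy]benzofuran-2(3H)-one
Product: 11 N,N,N-trimethyl-1-{2-oxo-6-[(triisopropylsilyl)oxy]-2,3-dihydrobenzofuran-3-yl}methanaminium iodide, via Mannich base 10 (not isolated)
Conditions: Me2N=CH2+ I− (1.05 equiv), iPr2NEt (1.05 equiv), CH2Cl2, −20 to 0 °C; then MeI (5 equiv), rt; precipitate with Et2O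
Reagents that add atoms: N,N-dimethylmethyleneiminium iodide (Eschenmoser's salt), C=[N+](C)C.[I-]; iodomethane, CI
Why: The acidic C3–H of the aryl lactone is aminomethylated by the iminium salt (Mannich reaction) and the amine is quaternised (Menshutkin reaction) to a storable precursor of the α-methylene lactone that later releases only non-acylating NMe3; the C3 stereocentre is racemic and is destroyed in step 8.

Step 8
Reactants: 7 6-hydroxy-2-methoxy-3-(3-methylbut-2-en-1-yl)-4-[(triisopropylsilyl)oxy]benzaldehyde; 11 N,N,N-trimethyl-1-{2-oxo-6-[(triisopropylsilyl)oxy]-2,3-dihydrobenzofuran-3-yl}methanaminium iodide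
Product: 16 7,4'-bis-O-(triisopropylsilyl)dehydroglyasperin C, via methylene lactone 12 (not isolated), via aryloxymethyl lactone 13 (not isolated), via spiro aldol adduct 14 (not isolated), via fused beta-lactone 15 (not isolated)
Conditions: DBU (2.5 equiv), 4 Å MS, MeCN, 40 °C, 11 (1.05 equiv) added over 2 h, then 60 °C, Ar; pH 7 buffer work-up
Reagents that add atoms: none
Why: Proposed new method: DBU eliminates NMe3 from 11 to give the α-methylene lactone 12, the phenoxide of 7 adds to it (oxa-Michael) to give the aromatic 2-oxidobenzofuran enolate of 13, which closes ring C by a six-membered aldol onto the ortho aldehyde (spiro aldolate 14), the cis alkoxide then attacks the neighbouring aryl-ester carbonyl to form the second ring (β-lactone 15) with release of the ring B 2'-phenoxide, and the 4-aryl-β-lactone loses CO2 to set the C3=C4 bond, every earlier step being reversible so that CO2 loss funnels the sequence; the closest known reactions are the salicylaldehyde–acrylate oxa-Michael/aldol chromene synthesis, the cyclisation of aryl-ester aldolates to β-lactones (Danheiser type) and the thermal decarboxylation of β-lactones to alkenes, and the stereocentres of 13–15 all become sp2 so none remains.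

Step 9
Reactants: 16 7,4'-bis-O-(triisopropylsilyl)dehydroglyasperin C
Product: 17 dehydroglyasperin C
Conditions: Bu4NF (2.2 equiv), AcOH (2.5 equiv), THF, 0 °C, Ar; pH 6–7 buffer work-up
Reagents that add atoms: none
Why: Fluoride cleaves both aryl Si–O bonds (desilylation) at 0 °C while acetic acid buffers the phenoxides, and since no strong acid is present neither pterocarpan closure of the 2'-hydroxy-isoflav-3-ene nor cyclisation of the prenyl group can occur.

## Compound list

1 | 2,4,6-trihydroxybenzaldehyde | O=Cc1c(O)cc(O)cc1O | starting material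
2 | 2-hydroxy-4,6-bis(methoxymethoxy)benzaldehyde | O=Cc1c(O)cc(OCOC)cc1OCOC | intermediate
3 | 2-[(2-methylbut-3-en-2-yl)oxy]-4,6-bis(methoxymethoxy)benzaldehyde (not isolated) | O=Cc1c(OC(C)(C)C=C)cc(OCOC)cc1OCOC | intermediate
4 | 2-hydroxy-4,6-bis(methoxymethoxy)-3-(3-methylbut-2-en-1-yl)benzaldehyde | O=Cc1c(O)c(CC=C(C)C)c(OCOC)cc1OCOC | intermediate
5 | 2-methoxy-4,6-bis(methoxymethoxy)-3-(3-methylbut-2-en-1-yl)benzaldehyde | O=Cc1c(OC)c(CC=C(C)C)c(OCOC)cc1OCOC | intermediate
6 | 4,6-dihydroxy-2-methoxy-3-(3-methylbut-2-en-1-yl)benzaldehyde | O=Cc1c(OC)c(CC=C(C)C)c(O)cc1O | intermediate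
7 | 6-hydroxy-2-methoxy-3-(3-methylbut-2-en-1-yl)-4-[(triisopropylsilyl)oxy]benzaldehyde | O=Cc1c(OC)c(CC=C(C)C)c(O[Si](C(C)C)(C(C)C)C(C)C)cc1O | intermediate
8 | 6-hydroxybenzofuran-2(3H)-one | O=C1Cc2ccc(O)cc2O1 | starting material
9 | 6-[(triisopropylsilyl)oxy]benzofuran-2(3H)-one | O=C1Cc2ccc(O[Si](C(C)C)(C(C)C)C(C)C)cc2O1 | intermediate
10 | 3-[(dimethylamino)methyl]-6-[(triisopropylsilyl)oxy]benzofuran-2(3H)-one (racemic, not isolated) | CN(C)CC1C(=O)Oc2cc(O[Si](C(C)C)(C(C)C)C(C)C)ccc21 | intermediate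
11 | N,N,N-trimethyl-1-{2-oxo-6-[(triisopropylsilyl)oxy]-2,3-dihydrobenzofuran-3-yl}methanaminium iodide (racemic) | C[N+](C)(C)CC1C(=O)Oc2cc(O[Si](C(C)C)(C(C)C)C(C)C)ccc21.[I-] | intermediate
12 | 3-methylene-6-[(triisopropylsilyl)oxy]benzofuran-2(3H)-one (not isolated) | C=C1C(=O)Oc2cc(O[Si](C(C)C)(C(C)C)C(C)C)ccc21 | intermediate
13 | 2-methoxy-3-(3-methylbut-2-en-1-yl)-6-({2-oxo-6-[(triisopropylsilyl)oxy]-2,3-dihydrobenzofuran-3-yl}methoxy)-4-[(triisopropylsilyl)oxy]benzaldehyde (racemic, not isolated; present as its enolate) | O=Cc1c(OC)c(CC=C(C)C)c(O[Si](C(C)C)(C(C)C)C(C)C)cc1OCC1C(=O)Oc2cc(O[Si](C(C)C)(C(C)C)C(C)C)ccc21 | intermediate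
14 | 4-hydroxy-5-methoxy-6-(3-methylbut-2-en-1-yl)-7,6'-bis[(triisopropylsilyl)oxy]spiro[chromane-3,3'-benzofuran]-2'-one (racemic, both diastereomers in equilibrium; the one with 4-OH cis to the lactone carbonyl reacts on; not isolated) | COc1c2c(cc(O[Si](C(C)C)(C(C)C)C(C)C)c1CC=C(C)C)OCC1(C2O)C(=O)Oc2cc(O[Si](C(C)C)(C(C)C)C(C)C)ccc21 | intermediate
15 | β-lactone (oxetan-2-one) fused across C3–C4 of the chromane, C3 carrying the 2-hydroxy-4-[(triisopropylsilyl)oxy]phenyl group; 5-OMe, 6-prenyl, 7-OTIPS (cis ring fusion, racemic, not isolated) | COc1c2c(cc(O[Si](C(C)C)(C(C)C)C(C)C)c1CC=C(C)C)OCC1(c3ccc(O[Si](C(C)C)(C(C)C)C(C)C)cc3O)C(=O)OC21 | intermediate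
16 | 2-{5-methoxy-6-(3-methylbut-2-en-1-yl)-7-[(triisopropylsilyl)oxy]-2H-chromen-3-yl}-5-[(triisopropylsilyl)oxy]phenol (7,4'-bis-O-TIPS dehydroglyasperin C) | COc1c2c(cc(O[Si](C(C)C)(C(C)C)C(C)C)c1CC=C(C)C)OCC(c1ccc(O[Si](C(C)C)(C(C)C)C(C)C)cc1O)=C2 | intermediate
17 | dehydroglyasperin C, 4-[7-hydroxy-5-methoxy-6-(3-methylbut-2-en-1-yl)-2H-chromen-3-yl]benzene-1,3-diol (achiral) | COc1c2c(cc(O)c1CC=C(C)C)OCC(c1ccc(O)cc1O)=C2 | target

## Step count and risks

Total step count: 9. Longest linear sequence: 7 (steps 1–5, 8, 9).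

Steps most likely to fail:

**Step 8 (the one-flask ring C construction).** The methylene lactone 12 may oligomerise, the phenoxide of 7 may add through carbon instead of oxygen, or the aldol onto the electron-rich aldehyde may be too slow. The fallback sets out from 7 and 9 and comes back at 17. Knoevenagel condensation of 7 with lactone 9 (Et3N, PhMe, 80 °C), followed in the same flask by transfer of the lactone acyl group to the ring A phenoxide, gives the 3-arylcoumarin F1. Its liberated 2'-OH is silylated (iPr3SiOTf, 2,6-lutidine, CH2Cl2) to the tris-silyl coumarin F2. iBu2AlH (CH2Cl2, −78 to 0 °C) opens the lactone to the (Z)-allylic alcohol phenol F3. Mitsunobu closure (PPh3, DIAD, THF, 0 °C) forms the O1–C2 bond and gives the tris-silyl isoflav-3-ene F4. Bu4NF/AcOH as in step 9 then gives 17.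

**Step 7 (Mannich reaction and quaternisation).** The Mannich base 10 may lose dimethylamine before it is quaternised, or be aminomethylated twice. The fallback sets out from 7 (and uses 9) and comes back at 13. Aldehyde 7 is O-alkylated with excess BrCH2Cl (Cs2CO3, DMF, rt) to the aryl chloromethyl ether F5. The DBU enolate of lactone 9 is then C-alkylated by F5 (MeCN, 0 °C) to give 13 directly. More DBU at 40–60 °C carries 13 through 14 and 15 to 16 as in step 8.

**Step 2 (O-tert-prenylation and Claisen shift).** Palladium may equilibrate the tertiary ether 3 to the linear O-prenyl ether, which would rearrange to the wrong (1,1-dimethylallyl) C-product, or the chelated phenol may react sluggishly. The fallback sets out from 2 and comes back at 3. Copper-catalysed propargylation of 2 with 2-methylbut-3-yn-2-yl trifluoroacetate (CuCl2 1 mol%, DBU, MeCN, 0 °C) gives the 1,1-dimethylpropargyl ether F6. Semi-hydrogenation (H2, Pd on CaCO3 poisoned with Pb(OAc)2, quinoline, EtOAc, rt) gives the 1,1-dimethylallyl ether 3, which is heated as in step 2 to give 4.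

## Further compounds

F1 | step 8 | 3-{2-hydroxy-4-[(triisopropylsilyl)oxy]phenyl}-5-methoxy-6-(3-methylbut-2-en-1-yl)-7-[(triisopropylsilyl)oxy]-2H-chromen-2-one | COc1c2c(cc(O[Si](C(C)C)(C(C)C)C(C)C)c1CC=C(C)C)OC(=O)C(c1ccc(O[Si](C(C)C)(C(C)C)C(C)C)cc1O)=C2
F2 | step 8 | 3-{2,4-bis[(triisopropylsilyl)oxy]phenyl}-5-methoxy-6-(3-methylbut-2-en-1-yl)-7-[(triisopropylsilyl)oxy]-2H-chromen-2-one | COc1c2c(cc(O[Si](C(C)C)(C(C)C)C(C)C)c1CC=C(C)C)OC(=O)C(c1ccc(O[Si](C(C)C)(C(C)C)C(C)C)cc1O[Si](C(C)C)(C(C)C)C(C)C)=C2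
F3 | step 8 | 2-[(Z)-2-{2,4-bis[(triisopropylsilyl)oxy]phenyl}-3-hydroxyprop-1-en-1-yl]-3-methoxy-4-(3-methylbut-2-en-1-yl)-5-[(triisopropylsilyl)oxy]phenol | COc1c(/C=C(\CO)c2ccc(O[Si](C(C)C)(C(C)C)C(C)C)cc2O[Si](C(C)C)(C(C)C)C(C)C)c(O)cc(O[Si](C(C)C)(C(C)C)C(C)C)c1CC=C(C)C
F4 | step 8 | 3-{2,4-bis[(triisopropylsilyl)oxy]phenyl}-5-methoxy-6-(3-methylbut-2-en-1-yl)-7-[(triisopropylsilyl)oxy]-2H-chromene | COc1c2c(cc(O[Si](C(C)C)(C(C)C)C(C)C)c1CC=C(C)C)OCC(c1ccc(O[Si](C(C)C)(C(C)C)C(C)C)cc1O[Si](C(C)C)(C(C)C)C(C)C)=C2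
F5 | step 7 | 6-(chloromethoxy)-2-methoxy-3-(3-methylbut-2-en-1-yl)-4-[(triisopropylsilyl)oxy]benzaldehyde | O=Cc1c(OC)c(CC=C(C)C)c(O[Si](C(C)C)(C(C)C)C(C)C)cc1OCCl
F6 | step 2 | 2-[(2-methylbut-3-yn-2-yl)oxy]-4,6-bis(methoxymethoxy)benzaldehyde | O=Cc1c(OC(C)(C)C#C)cc(OCOC)cc1OCOC
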